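**Retrosynthetic overview**
1. Target 15 ⇒ silyl ether 14 ⇒ (alkyl C–O bond, Mitsunobu) eugenol 1 + primary alcohol 13; the C3 CH2O carbon is carried as an ester until then.
2. trans-Ester 12 ⇒ (bond from C2 of the dihydrofuran ring to C1 of the guaiacyl ring) flat, achiral benzofuran ester 5 + arylboronic acid 10, joined by an enantioselective dearomative 1,4-arylation; C3 epimerisation then funnels the cis/trans mixture into trans.
3. Enabling feature: C2 lies between ring oxygen O1 and C3, and C3 bears the carbon that becomes CH2OAr. With that carbon as CO2Et, the unit O1–C2=C3–C=O of the benzofuran is a cyclic β-aryloxyacrylate with C2 as the electrophilic β-carbon, and the C3–H of the adduct is acidic, so trans is reached by equilibration.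
4. 5 ⇒ salicylaldehyde 2 + ethyl diazoacetate 3 (aryl-shift homologation, hemiacetal, dehydration); 2 ⇒ eugenol 1 (ortho-formylation); 10 ⇒ 4-bromo-2-methoxyphenol 6.
5. Ring order: both benzene rings are bought; the furan ring is the only ring built (step 2, aromatic) and is dearomatised to the 2,3-dihydrofuran in step 5.

Key step: step 5

Remark (assumption): the sense of induction of the chiral diene on this new substrate class cannot be assigned with certainty; the route is written with (R,R)-Ph-bod* ((1R,4R)-2,5-diphenylbicyclo[2.2.2]octa-2,5-diene), and the commercial antipode is to be used if the opposite C2 face is attacked.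

**Route**

Step 1
Reactants: 1 eugenol (4-allyl-2-methoxyphenol)
Product: 2 5-allyl-2-hydroxy-3-methoxybenzaldehyde
Conditions: MgCl2, Et3N, (CH2O)n, MeCN, reflux; then 1 M HCl
Reagents that add atoms: paraformaldehyde (as formaldehyde), C=O
Why: Magnesium-phenoxide-directed ortho-formylation (Casnati–Skattebøl) should deliver formaldehyde to the only free ortho position of eugenol, the chelated salicyl alcohol being oxidised to the aldehyde by hydride transfer to a second formaldehyde.

Step 2
Reactants: 2 5-allyl-2-hydroxy-3-methoxybenzaldehyde; 3 ethyl diazoacetate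
Product: 5 ethyl 5-allyl-7-methoxybenzofuran-3-carboxylate, via hemiacetal 4 (not isolated)
Conditions: HBF4·OEt2 (10 mol%), CH2Cl2, rt; then TsOH·H2O (10 mol%), PhMe, 80 °C
Reagents that add atoms: none
Why: Acid-catalysed addition of the diazo ester to the aldehyde with 1,2-aryl shift and loss of N2 (a Roskamp-type homologation diverted to aryl migration by the electron-rich ring) should give the α-formyl arylacetate, trapped by the ortho phenol as hemiacetal 4, which acid-catalysed dehydration aromatises to the benzofuran-3-carboxylate.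

Step 3
Reactants: 6 4-bromo-2-methoxyphenol
Product: 7 (4-bromo-2-methoxyphenoxy)triisopropylsilane
Conditions: TIPSCl, imidazole, DMF, rt
Reagents that add atoms: triisopropylsilyl chloride, CC(C)[Si](Cl)(C(C)C)C(C)C
Why: Standard imidazole-mediated O-silylation of a phenol; TIPS is chosen because it should survive the basic stages of step 5 and leave with fluoride at the end.

Step 4
Reactants: 7 (4-bromo-2-methoxyphenoxy)triisopropylsilane
Product: 10 [3-methoxy-4-(triisopropylsilyloxy)phenyl]boronic acid, via aryllithium 8 (not isolated), via lithium triisopropoxyborate 9 (not isolated)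
Conditions: n-BuLi, THF, −78 °C; B(OiPr)3, −78 °C to rt; dilute HCl to pH 5
Reagents that add atoms: triisopropyl borate, CC(C)OB(OC(C)C)OC(C)C; water, O; n-butyllithium, [Li]CCCC (lithium of intermediates 8 and 9 only)
Why: Bromine–lithium exchange followed by borylation and hydrolysis of the ate complex is the standard arylboronic acid synthesis; the lithium sits para to the silyloxy group, so no retro-Brook silyl shift is possible.

Step 5
Reactants: 5 ethyl 5-allyl-7-methoxybenzofuran-3-carboxylate; 10 [3-methoxy-4-(triisopropylsilyloxy)phenyl]boronic acid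
Product: 12 ethyl (2S,3S)-5-allyl-7-methoxy-2-[3-methoxy-4-(triisopropylsilyloxy)phenyl]-2,3-dihydrobenzofuran-3-carboxylate (trans), via cis ester 11 (not isolated)
Conditions: [RhCl(C2H4)2]2 (2.5 mol%), (R,R)-Ph-bod* (5.5 mol%), KOH (0.3 equiv), 10 (3 equiv), dioxane/H2O 10:1, 60 °C; then SiO2 filtration, NaOEt (0.2 equiv), EtOH, 0 °C to rt
Reagents that add atoms: none
Why: Proposed new method: transmetalation of 10 to the chiral diene–Rh(I) hydroxide should give an aryl–Rh that inserts syn across C2=C3 of 5, with the aryl going to C2 (the β-carbon of the O1–C2=C3–C=O unit) and rhodium ending as the oxa-π-allyl ester enolate, which water protonates to return Rh–OH; the closest known reaction types are the Rh-catalysed asymmetric 1,4-addition of arylboronic acids to chromones and coumarins (Hayashi–Miyaura reaction) and dearomative conjugate additions to acceptor-substituted benzofurans and indoles. No ring is closed; the aromatic furan ring is dearomatised to the 2,3-dihydrofuran. C2 is set by the ligand, which selects the enantioface of the flat C2=C3 bond at insertion, and C3 is set thermodynamically, because the kinetic protonation mixture (cis ester 11 beside trans ester) equilibrates through the ester enolate under NaOEt to the trans ester, with C2 aryl and C3 ester on opposite faces. The step needs regioselectivity for C2 over C3, which the C3 ester and ring oxygen O1 secure by polarising the double bond, and chemoselectivity over the C5 allyl alkene, which carries no activating group. It also needs the C2–O1 bond to stay intact, which the ring secures because that bond lies in the nodal plane of the enolate π system (the reverse of a 5-endo-trig closure). The silyl ether keeps the para oxygen from becoming a phenoxide that could open the ring through a quinone methide and erode C2.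

Step 6
Reactants: 12 trans ester
Product: 13 [(2S,3R)-5-allyl-7-methoxy-2-[3-methoxy-4-(triisopropylsilyloxy)phenyl]-2,3-dihydrobenzofuran-3-yl]methanol
Conditions: DIBAL-H (2.5 equiv), CH2Cl2, −78 to 0 °C; Rochelle salt
Reagents that add atoms: none
Why: Hydride reduction of the ester to the primary alcohol at low temperature should leave the silyl ether and both allyl groups untouched and removes the acidic C3–H, fixing the trans configuration (the C3 descriptor changes from S to R by priority only).

Step 7
Reactants: 13 primary alcohol; 1 eugenol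
Product: 14 triisopropylsilyl ether of the target, (2S,3R)-5-allyl-3-[(4-allyl-2-methoxyphenoxy)methyl]-7-methoxy-2-[3-methoxy-4-(triisopropylsilyloxy)phenyl]-2,3-dihydrobenzofuran
Conditions: PPh3, DIAD, THF, 0 °C to rt
Reagents that add atoms: none
Why: Mitsunobu etherification of a primary alcohol with a phenol of pKa about 10 should form the alkyl aryl ether at the CH2 carbon without touching either stereocentre.

Step 8
Reactants: 14 triisopropylsilyl ether of the target
Product: 15 target, 4-[(2S,3R)-5-allyl-3-[(4-allyl-2-methoxyphenoxy)methyl]-7-methoxy-2,3-dihydrobenzofuran-2-yl]-2-methoxyphenol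
Conditions: TBAF, AcOH (1.2 equiv each), THF, 0 °C
Reagents that add atoms: none
Why: Fluoride-induced cleavage of the aryl silyl ether, buffered with acetic acid so that the liberated para-phenoxide is protonated at once and C2 is not opened through a quinone methide.

**Compound list**
1 | eugenol (4-allyl-2-methoxyphenol) | C=CCc1ccc(O)c(OC)c1 | starting material
2 | 5-allyl-2-hydroxy-3-methoxybenzaldehyde | C=CCc1cc(C=O)c(O)c(OC)c1 | intermediate
3 | ethyl diazoacetate | CCOC(=O)C=[N+]=[N-] | starting material
4 | ethyl 5-allyl-2-hydroxy-7-methoxy-2,3-dihydrobenzofuran-3-carboxylate (hemiacetal, mixture of stereoisomers) | CCOC(=O)C1C(O)Oc2c(OC)cc(CC=C)cc12 | intermediate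
5 | ethyl 5-allyl-7-methoxybenzofuran-3-carboxylate | CCOC(=O)c1coc2c(OC)cc(CC=C)cc12 | intermediate
6 | 4-bromo-2-methoxyphenol | COc1cc(Br)ccc1O | starting material
7 | (4-bromo-2-methoxyphenoxy)triisopropylsilane | COc1cc(Br)ccc1O[Si](C(C)C)(C(C)C)C(C)C | intermediate
8 | [3-methoxy-4-(triisopropylsilyloxy)phenyl]lithium | COc1cc([Li])ccc1O[Si](C(C)C)(C(C)C)C(C)C | intermediate
9 | lithium triisopropoxy[3-methoxy-4-(triisopropylsilyloxy)phenyl]borate | COc1cc([B-](OC(C)C)(OC(C)C)OC(C)C)ccc1O[Si](C(C)C)(C(C)C)C(C)C.[Li+] | intermediate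
10 | [3-methoxy-4-(triisopropylsilyloxy)phenyl]boronic acid | COc1cc(B(O)O)ccc1O[Si](C(C)C)(C(C)C)C(C)C | intermediate
11 | ethyl (2S,3R)-5-allyl-7-methoxy-2-[3-methoxy-4-(triisopropylsilyloxy)phenyl]-2,3-dihydrobenzofuran-3-carboxylate (cis) | CCOC(=O)[C@@H]1c2cc(CC=C)cc(OC)c2O[C@@H]1c1ccc(O[Si](C(C)C)(C(C)C)C(C)C)c(OC)c1 | intermediate
12 | ethyl (2S,3S)-5-allyl-7-methoxy-2-[3-methoxy-4-(triisopropylsilyloxy)phenyl]-2,3-dihydrobenzofuran-3-carboxylate (trans) | CCOC(=O)[C@H]1c2cc(CC=C)cc(OC)c2O[C@@H]1c1ccc(O[Si](C(C)C)(C(C)C)C(C)C)c(OC)c1 | intermediate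
13 | [(2S,3R)-5-allyl-7-methoxy-2-[3-methoxy-4-(triisopropylsilyloxy)phenyl]-2,3-dihydrobenzofuran-3-yl]methanol | OC[C@H]1c2cc(CC=C)cc(OC)c2O[C@@H]1c1ccc(O[Si](C(C)C)(C(C)C)C(C)C)c(OC)c1 | intermediate
14 | (2S,3R)-5-allyl-3-[(4-allyl-2-methoxyphenoxy)methyl]-7-methoxy-2-[3-methoxy-4-(triisopropylsilyloxy)phenyl]-2,3-dihydrobenzofuran | C=CCc1ccc(OC[C@H]2c3cc(CC=C)cc(OC)c3O[C@@H]2c2ccc(O[Si](C(C)C)(C(C)C)C(C)C)c(OC)c2)c(OC)c1 | intermediate
15 | 4-[(2S,3R)-5-allyl-3-[(4-allyl-2-methoxyphenoxy)methyl]-7-methoxy-2,3-dihydrobenzofuran-2-yl]-2-methoxyphenol | C=CCc1ccc(OC[C@H]2c3cc(CC=C)cc(OC)c3O[C@@H]2c2ccc(O)c(OC)c2)c(OC)c1 | target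

**Count**
Total steps: 8. Longest linear sequence: 6 (steps 1, 2, 5, 6, 7, 8); steps 3 and 4 form a two-step branch that joins at step 5.

**Steps most likely to fail**

Step 5. The push–pull heteroaromatic acrylate may insert too slowly into the aryl–rhodium bond, so that protodeboronation of 10 wins. Face discrimination at C2 may be insufficient, rhodium may isomerise the allyl group, and the ethoxide stage may equilibrate incompletely or remove the silyl group. Fallback (known chemistry, same C2–aryl bond made on the aromatic stage): 5 is magnesiated at C2 with TMPMgCl·LiCl (THF, −40 °C) and quenched with iodine to give ethyl 5-allyl-2-iodo-7-methoxybenzofuran-3-carboxylate F1. Suzuki–Miyaura coupling of F1 with 10 (Pd(dppf)Cl2, K3PO4, dioxane/H2O, 50 °C) should give ethyl 5-allyl-7-methoxy-2-[3-methoxy-4-(triisopropylsilyloxy)phenyl]benzofuran-3-carboxylate F2. Dissolving-metal conjugate reduction (Mg, MeOH, 0 °C to rt), with thermodynamic protonation and transesterification, should give the racemic trans methyl ester, methyl rac-(2S,3S)-5-allyl-7-methoxy-2-[3-methoxy-4-(triisopropylsilyloxy)phenyl]-2,3-dihydrobenzofuran-3-carboxylate F3. Preparative chiral-phase chromatography would then furnish the (2S,3S)-methyl ester F4, and DIBAL-H reduction of F4 returns to the route at 13.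

Step 2. The diazo ester may be consumed by O–H insertion into the phenol or by hydride shift instead of aryl shift, and the electron-rich allyl arene may oligomerise during the acid dehydration. Fallback (ring built by C–C coupling instead of aldehyde homologation): eugenol 1 is iodinated ortho to the hydroxyl (iodine–morpholine complex, CH2Cl2, 0 °C) to give 4-allyl-2-iodo-6-methoxyphenol F5. Oxa-Michael addition of F5 to ethyl propiolate (N-methylmorpholine, CH2Cl2, rt) should give ethyl (E)-3-(4-allyl-2-iodo-6-methoxyphenoxy)acrylate F6. Intramolecular Heck cyclisation of F6 (Pd(OAc)2, PPh3, Et3N, MeCN, 80 °C) returns to the route at 5.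

Step 7. The alkoxyphosphonium of the β-branched alcohol may eliminate towards C3 or be displaced too slowly, so that the hydrazide is alkylated instead of the phenol. Fallback (two-step sulfonate activation and Williamson displacement instead of redox condensation): 13 is converted with MsCl/Et3N (CH2Cl2, 0 °C) into [(2S,3R)-5-allyl-7-methoxy-2-[3-methoxy-4-(triisopropylsilyloxy)phenyl]-2,3-dihydrobenzofuran-3-yl]methyl methanesulfonate F7. Displacement of F7 with eugenol 1 (K2CO3, NaI cat., butanone, 70 °C) returns to the route at 14.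

**Further compounds**
F1 | step 5 | ethyl 5-allyl-2-iodo-7-methoxybenzofuran-3-carboxylate | CCOC(=O)c1c(I)oc2c(OC)cc(CC=C)cc12
F2 | step 5 | ethyl 5-allyl-7-methoxy-2-[3-methoxy-4-(triisopropylsilyloxy)phenyl]benzofuran-3-carboxylate | CCOC(=O)c1c(-c2ccc(O[Si](C(C)C)(C(C)C)C(C)C)c(OC)c2)oc2c(OC)cc(CC=C)cc12
F3 | step 5 | methyl rac-(2S,3S)-5-allyl-7-methoxy-2-[3-methoxy-4-(triisopropylsilyloxy)phenyl]-2,3-dihydrobenzofuran-3-carboxylate (racemic trans, both enantiomers written) | COC(=O)[C@H]1c2cc(CC=C)cc(OC)c2O[C@@H]1c1ccc(O[Si](C(C)C)(C(C)C)C(C)C)c(OC)c1.COC(=O)[C@@H]1c2cc(CC=C)cc(OC)c2O[C@H]1c1ccc(O[Si](C(C)C)(C(C)C)C(C)C)c(OC)c1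
F4 | step 5 | methyl (2S,3S)-5-allyl-7-methoxy-2-[3-methoxy-4-(triisopropylsilyloxy)phenyl]-2,3-dihydrobenzofuran-3-carboxylate | COC(=O)[C@H]1c2cc(CC=C)cc(OC)c2O[C@@H]1c1ccc(O[Si](C(C)C)(C(C)C)C(C)C)c(OC)c1
F5 | step 2 | 4-allyl-2-iodo-6-methoxyphenol | C=CCc1cc(I)c(O)c(OC)c1
F6 | step 2 | ethyl (E)-3-(4-allyl-2-iodo-6-methoxyphenoxy)acrylate | CCOC(=O)/C=C/Oc1c(I)cc(CC=C)cc1OC
F7 | step 7 | [(2S,3R)-5-allyl-7-methoxy-2-[3-methoxy-4-(triisopropylsilyloxy)phenyl]-2,3-dihydrobenzofuran-3-yl]methyl methanesulfonate | CS(=O)(=O)OC[C@H]1c2cc(CC=C)cc(OC)c2O[C@@H]1c1ccc(O[Si](C(C)C)(C(C)C)C(C)C)c(OC)c1
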